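The runs were computed for an exercise, and the scatter is random.

Start from the balance. In the flask we charge G and L alike, 0.020 M and 0.0200 M, and each Q takes one G and one L.

| setting | ochre | violet | green | flask |
|---|---|---|---|---|
| G | 0.020 M | 0.020 M | 0.010 M | 0.020 M |
| L | 0.010 M | 0.040 M | 0.020 M | 0.0200 M |
| remark | run made earlier | run made earlier | run made earlier |  |
| time |  |  |  | 80 min |

| run | time / min | Q / % | Z / % |
|---|---|---|---|
| ochre | 6.00 | 8.7 | 26.2 |
| ochre | 20.0 | 18.9 | 4.3 |
| ochre | 30.0 | 20.4 | 2.0 |
| ochre | 50.0 | 21.7 | 0.3 |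
| ochre | 80.0 | 21.8 | 0 |
| ochre | 90.0 | 22.3 | 0.1 |
| violet | 8.00 | 34.6 | 7.4 |
| violet | 12.0 | 39.8 | 2.3 |
| violet | 20.0 | 41.9 | 0 |
| violet | 40.0 | 42.0 | 0 |
| violet | 60.0 | 42.4 | 0 |
| violet | 90.0 | 42.2 | 0 |
| green | 8.00 | 36.5 | 16.7 |
| green | 25.0 | 49.1 | 1.1 |
| green | 40.0 | 50.6 | 0.2 |
| green | 60.0 | 50.4 | 0.1 |
| green | 90.0 | 50.7 | 0 |

(each reading ± 0.3 percentage points)

- percentages count the G that a species holds: one X or D counts as two
- solid, in amounts per volume of the solution: G
- the numbers in the tables scatter by 0.3 percentage points (one standard deviation)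
- on the list of suspects stand: G <-> Z; Z + L -> Q; 2 Z -> X; 2 G -> D
- at the start none of G is in solution
- Z means what is dissolved; the solid is not counted in it

- how much Q there is at 80 min, in percent of the G charged
- concentration of Z in solution at 80 min, in percent of saturation

With the main step by itself, G dissolving to Z and Z taking L, this balance allows Q up to 100 per cent of the G charged. The earlier runs stand lower. In the ochre run L allows 50.0%, yet Q levels at 22.1%, and in the violet run, with 0.040 M of L, it levels at 42.3%.

Now we add the loss on the solid, 2 G to D. It takes no L, so we let it enter as one constant M of a curve for Q at this charge of G, the same in both runs.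

Then we add 2 Z to X. Z now has L and a second Z to react with, and we try the curve Q = M L/(L + K). From the two plateaus we read 0.0176 M as the split amount K, the constant of this curve that gives the amount of L at which Q stands at half of M, at this charge of G, with M at 61.0%. Both are fit constants of the curve. Our reckoning for the flask is Q at 32.4%. Z reads 0% in the ochre run at 80.0 min, so we expect it near zero against saturation.

The forecast says Q 33% and Z 0.01% of saturation: “A saturating interpolation in L gives about 33% at L 0.02.” Our Q is slightly lower.

The flask gives Q 32.2% and Z 0% of saturation.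

    G ⇌ Z, rate k1*(cs1 - [Z]) while solid is left; crystals form when [Z] > cs1 (solubility = 14.0 mM, k = 0.170 min⁻¹)
    Z + L → Q (k = 8.90 L mol⁻¹ min⁻¹)
    2 Z → X (k = 17.0 L mol⁻¹ min⁻¹)
    2 G → D (k = 11.0 L mol⁻¹ min⁻¹)

At 2.68 min Z goes to Q 1.3 times as fast as to X in the flask. The flask ends with Q 32.2% beside X 21.3%. For the neighbour flask with 0.0050 M of L, the same split amount gives 13.5%, and that flask holds Q 13.1% beside X 39.3%.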